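## The problem

The target, methyl 2-[2-(hydroxymethyl)-4,6-dimethoxyphenoxy]-4-methyl-6-(3-methylbut-2-enyloxy)benzoate, is two benzene rings joined only through a diaryl ether oxygen. It has no stereocentre, so nothing has to be controlled in space; the task is regiochemistry and functional-group tolerance. The ether oxygen is the difficult bond. On ring B (the dimethoxy ring) its carbon C1' lies between CH2OH (C2') and OMe (C6'), and on ring A (the benzoate ring) its carbon C6 is next to the ester carbon C1. Three of the four ortho positions are therefore occupied, the ring B phenol is hindered and electron-rich, and ring A offers only one ester as activation for a substitution. Ring A also carries two different oxygens (prenyloxy at C2, aryloxy at C6) on either side of the ester, and these must be told apart. The sensitive groups are the prenyl aryl ether (sigmatropic shift on heating, cleavage in acid), the electron-rich benzylic alcohol (ionises in acid) and the methyl ester, which the benzylic alkoxide can reach in base to form an eight-membered lactone. The enabling feature is that ring A carbons C1–C4 (CO2Me, O-prenyl, H, CH3) map atom for atom onto C3–C6 of a 3-methoxycarbonyl-4-alkoxy-6-methyl-2-pyranone, while the remaining pair C5(H)–C6(OAr) is a terminal ynol ether. Ring A can thus be grown onto an ether oxygen that is already in place.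

## Retrosynthesis

**Target 21 to silyl ether 20.** Only the O–Si bond is cut. The benzylic hydroxyl must be masked because the ynol ether is made with an alkyllithium, and a tert-butyldimethylsilyl ether survives that step and the cycloaddition. The forward reaction must release the alcohol without letting its alkoxide attack the ester.

**Silyl ether 20 to pyranone 7 and ynol ether 18.** Ring A is cut at C4–C5 and C1–C6, which leads back through the bridged lactone 19 to the two partners. The neighbouring cut, the aryl–oxygen bond itself, would require a substitution between a doubly ortho-substituted phenol and an ortho-substituted, electron-rich aryl halide. Here the oxygen is instead attached to an sp carbon, where hindrance is irrelevant, and the arene is built afterwards. The precursors are much simpler: 7 holds the ester, the prenyl ether and the methyl group in fixed positions, and 18 holds all of ring B. The forward reaction must give one regiochemistry (aryloxy ortho to the ester) and must run below the temperature at which the prenyl ether rearranges. Keeping the prenyl group on 7 rather than a placeholder saves two steps and is accepted on that condition.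

**Ynol ether 18 to dichlorovinyl ether 15.** The C≡C–H unit is traced through acetylide 17 and chloroalkyne 16 to the 1,2-dichlorovinyl ether 15 by double dehalogenation. This is the established way to an aryl ynol ether and requires only that the hydroxyl is protected, hence 15 from alcohol 14 and 14 from aldehyde 13.

**Dichlorovinyl ether 13 to phenol 10 and trichloroethylene 11.** The O–C(sp2) bond is cut; in the forward sense the phenoxide adds to dichloroacetylene 12 formed from 11. Carrying the benzylic carbon as the aldehyde at this stage avoids a free ortho-hydroxybenzyl alcohol, which would ionise easily. Aldehyde 10 comes from 2,4-dimethoxyphenol 8 by formylation at its only free ortho position, through hydroxymethyl phenol 9.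

**Pyranone 7 to hydroxypyranone 5 and prenol 6.** The allylic C–O bond is cut; O-alkylation of the vinylogous acid 5 must be selective for the 4-oxygen, and C3 is already blocked by the ester. Pyranone 5 is opened at the lactone C–O bond and at the C3–C4 bond to dimethyl malonate 1 and the acetylketene 3 released from dioxinone 2, by way of acylmalonate 4. Ring A is therefore derived from malonate and acetoacetate building blocks in two steps.

## Roads not taken

**Alternative 1:** Ring B is cut at C1'–C2' and C1'–C6', with the ether oxygen already present as the ring oxygen of coumaranone A1. In the forward direction catalytic KOt-Bu would add the C2 carbanion of A1 twice to the ynone–enone A2, closing ring B as the spiro-grisenone A3.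
- Merits: the diaryl ether is never formed between two hindered arenes, and the ring A ester would come from the coumaranone carbonyl in a later fragmentation. The double Michael spiroannulation of coumaranones onto methoxyethynyl vinyl ketones is known on closely related partners. In that respect this road is stronger than the chosen plan, whose cycloaddition is untested for aryl ynol ethers.
- Weak points: four operations follow A3 (dehydrogenation of ring B to the dienone level, methoxide-induced cleavage of the spiro C–C bond, O-methylation, desilylation), against one in the chosen plan. Two stereocentres are made only to be destroyed. A2 is itself a sensitive ynol ether ketone, its enone has an acidic γ-position next to the silyloxy group, and the dehydrogenation must spare the prenyl group and two electron-rich rings.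
- Comparison: the chosen plan offers a single aromatising step that delivers ring A at the final oxidation level, and a shorter route overall.

**Alternative 2:** Ring A is cut at C5–C6 and C1–C2. The silyl dienolate A4 would add to the aryloxypropiolate A5, and loss of methoxytrimethylsilane would give phenol A6, followed by O-prenylation and desilylation.
- Merits: the prenyl group is introduced after all thermal chemistry, which is better than the chosen plan, where it must survive the cycloaddition. A5 is a disubstituted and therefore more robust ynol ether than 18, and would come from the same acetylide 17 by methoxycarbonylation.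
- Weak points: A5 is a push–pull alkyne in which the aryloxy donor deactivates exactly the carbon that the nucleophilic diene terminus must attack. After a vinylogous Michael addition the β-aryloxy acrylate can expel the hindered phenoxide instead of closing the ring, which would destroy the ether bond. Ring closure also needs one geometry of the dienoate, and senecioate dienolates can react at the α-carbon. One more step follows the key step.
- Comparison: the chosen plan pairs a donor alkyne with an acceptor diene (matched, not mismatched), and its aromatisation by decarboxylation cannot eject the aryloxy group.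

**Alternative 3:** The C6–O bond and the C1–carboxyl bond of ring A are cut, and no ring is formed. CsF would release the aryne from silyl triflate A7, the phenoxide of A8 would add at C6, and the aryl anion at C1 would capture CO2 to give acid A9. Esterification, removal of the methoxymethyl group, prenylation and desilylation would follow.
- Merits: this is the most convergent road. Its ring B partner A8 is a simple, stable phenol with no ynol ether, and in robustness of the fragments it is better than the chosen plan. Addition to 3-alkoxyarynes reliably occurs distal to the alkoxy group.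
- Weak points: a doubly ortho-substituted phenoxide, itself reversibly carbonated under CO2, must intercept a short-lived aryne. The aryl anion is easily protonated, which would give the ether without the carboxyl group. A7 needs several steps of its own, and four steps follow the key step, one of them an acidic deprotection beside an acid-labile benzylic silyl ether.
- Comparison: the chosen plan needs no protecting group on ring A and makes its ring A fragment in two steps.

Key step: step 8

Assumption: the two bridgehead stereocentres of the transient lactone 19 are of no consequence (the target is achiral), so 19 is drawn without configuration as the racemate.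

## Route

Step 1
Reactants: 1 dimethyl malonate; 2 2,2,6-trimethyl-4H-1,3-dioxin-4-one
Product: 5 methyl 4-hydroxy-6-methyl-2-oxo-2H-pyran-3-carboxylate, via acetylketene 3 (not isolated), via dimethyl 2-(3-oxobutanoyl)malonate 4 (not isolated)
Conditions: NaH (2.2 equiv), THF, 0 °C; 2, PhMe, 110 °C; then 1 M HCl
Reagents that add atoms: none
Why: C-acylation of the malonate enolate by thermally generated acetylketene, then base-mediated lactonisation of the enolised diketone onto one ester (6-exo-trig acyl substitution); the same pyranone is the known outcome of malonate acylation with diketene.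

Step 2
Reactants: 5 methyl 4-hydroxy-6-methyl-2-oxo-2H-pyran-3-carboxylate; 6 3-methylbut-2-en-1-ol
Product: 7 methyl 6-methyl-4-(3-methylbut-2-enyloxy)-2-oxo-2H-pyran-3-carboxylate
Conditions: PPh3, DIAD, THF, 0 °C → rt
Reagents that add atoms: none
Why: Mitsunobu O-alkylation of a 4-hydroxy-2-pyranone, a vinylogous acid of suitable acidity; C3 is blocked by the ester so C-alkylation cannot compete, and the primary allylic alcohol should react by SN2 to give the linear prenyl ether.

Step 3
Reactants: 8 2,4-dimethoxyphenol
Product: 10 2-hydroxy-3,5-dimethoxybenzaldehyde, via 2-(hydroxymethyl)-4,6-dimethoxyphenol 9 (not isolated)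
Conditions: MgCl2, Et3N, (CH2O)n, MeCN, reflux; then 1 M HCl
Reagents that add atoms: paraformaldehyde (as formaldehyde), C=O
Why: Magnesium-mediated ortho-formylation (Casnati–Skattebøl): the magnesium phenoxide delivers formaldehyde to the only free ortho position, and the hydroxymethyl phenoxide 9 is oxidised by a second formaldehyde through an Oppenauer-type hydride transfer.

Step 4
Reactants: 10 2-hydroxy-3,5-dimethoxybenzaldehyde; 11 trichloroethylene
Product: 13 2-{[(E)-1,2-dichloroethenyl]oxy}-3,5-dimethoxybenzaldehyde, via dichloroacetylene 12 (not isolated)
Conditions: K2CO3, DMF, 70 °C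
Reagents that add atoms: none
Why: Known synthesis of aryl 1,2-dichlorovinyl ethers: K2CO3 dehydrochlorinates trichloroethylene, the phenoxide adds anti to the dichloroacetylene formed in solution, and protonation gives the E ether; the non-enolisable aldehyde should be inert.

Step 5
Reactants: 13 2-{[(E)-1,2-dichloroethenyl]oxy}-3,5-dimethoxybenzaldehyde
Product: 14 (2-{[(E)-1,2-dichloroethenyl]oxy}-3,5-dimethoxyphenyl)methanol
Conditions: NaBH4, MeOH, 0 °C
Reagents that add atoms: none
Why: Chemoselective borohydride reduction of an aromatic aldehyde; the dichlorovinyl ether is not reduced.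

Step 6
Reactants: 14 (2-{[(E)-1,2-dichloroethenyl]oxy}-3,5-dimethoxyphenyl)methanol
Product: 15 tert-butyl[(2-{[(E)-1,2-dichloroethenyl]oxy}-3,5-dimethoxyphenyl)methoxy]dimethylsilane
Conditions: TBSCl, imidazole, CH2Cl2, rt
Reagents that add atoms: tert-butyldimethylsilyl chloride, CC(C)(C)[Si](C)(C)Cl
Why: Standard silylation of a primary alcohol; it removes the acidic proton before the organolithium step and the ether survives n-BuLi at low temperature.

Step 7
Reactants: 15 tert-butyl[(2-{[(E)-1,2-dichloroethenyl]oxy}-3,5-dimethoxyphenyl)methoxy]dimethylsilane
Product: 18 tert-butyl[(2-ethynyloxy-3,5-dimethoxyphenyl)methoxy]dimethylsilane, via chloroethynyl aryl ether 16 (not isolated), via lithium aryloxyacetylide 17 (not isolated)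
Conditions: n-BuLi (2.3 equiv), THF, −78 → −40 °C; H2O, −78 °C; used at once
Reagents that add atoms: none
Why: Known conversion of 1,2-dichlorovinyl ethers into ynol ethers: deprotonation and loss of LiCl give chloroalkyne 16, a second equivalent of n-BuLi exchanges Cl for Li to give 17, and water protonates it; at −78 °C this should outrun ortho-lithiation between the two methoxy groups.

Step 8
Reactants: 7 methyl 6-methyl-4-(3-methylbut-2-enyloxy)-2-oxo-2H-pyran-3-carboxylate; 18 tert-butyl[(2-ethynyloxy-3,5-dimethoxyphenyl)methoxy]dimethylsilane
Product: 20 methyl 2-{2-[(tert-butyldimethylsilyloxy)methyl]-4,6-dimethoxyphenoxy}-4-methyl-6-(3-methylbut-2-enyloxy)benzoate, via bicyclic lactone 19 (not isolated)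
Conditions: 7 (1.5 equiv), 18 (1.0 equiv), PhMe (1 M), 4 Å MS, 80 °C, sealed tube
Reagents that add atoms: none
Why: Proposed new method: an aryl ethynyl ether has not been shown as dienophile toward a 4-alkoxy-2-pyranone-3-carboxylate; the closest known reaction type is the inverse-electron-demand Diels–Alder reaction of 2-pyranone-3-carboxylates with ketene acetals, ynamines and alkyl ynol ethers followed by loss of CO2. The HOMO of 18 is polarised by oxygen toward the terminal CH and the LUMO of 7 is largest at C6, the position vinylogous to both the lactone and the ester carbonyl, so the CH–C6 bond should lead in an asynchronous (at the limit zwitterionic, malonate-type anion and oxygen-stabilised vinyl cation) transition state that is completed between the oxygen-bearing alkyne carbon and C3. Ring A is thus closed by an intermolecular [4+2] cycloaddition joining four pyranone carbons to the two alkyne carbons, giving the 2-oxabicyclo[2.2.2]octadienone 19. Because the dienophile is an alkyne, 19 already holds two ring double bonds, and retro-[4+2] loss of CO2 gives the benzene ring directly and irreversibly, with no elimination step. The two bridgehead stereocentres of 19 are transient and no stereocentre remains. The step needs regioselectivity (aryloxy ortho and not meta to the ester), secured by the matched polarisation of both partners, and it must spare the prenyl ether, secured by the 80 °C ceiling, since the only [3,3] terminus in 7 is the quaternary C3 and the aryl prenyl ether of 20 rearranges only at much higher temperature. The aryl group of 18, substituted at both ortho positions, should slow self-condensation of the alkyne, and an aryl ynol ether has no β-hydrogen for the retro-ene loss of ketene that limits alkyl ynol ethers on heating.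

Step 9
Reactants: 20 methyl 2-{2-[(tert-butyldimethylsilyloxy)methyl]-4,6-dimethoxyphenoxy}-4-methyl-6-(3-methylbut-2-enyloxy)benzoate
Product: 21 methyl 2-[2-(hydroxymethyl)-4,6-dimethoxyphenoxy]-4-methyl-6-(3-methylbut-2-enyloxy)benzoate
Conditions: TBAF, AcOH (1 equiv each), THF, 0 °C → rt
Reagents that add atoms: none
Why: Fluoride cleavage of a primary silyl ether; the acetic acid buffer keeps the released benzylic alkoxide protonated so that it cannot attack the neighbouring methyl ester, and the prenyl ether and ester are untouched.

## Compound list

1 | dimethyl malonate | COC(=O)CC(=O)OC | starting material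
2 | 2,2,6-trimethyl-4H-1,3-dioxin-4-one | CC1=CC(=O)OC(C)(C)O1 | starting material
3 | acetylketene (but-1-ene-1,3-dione) | CC(=O)C=C=O | intermediate
4 | dimethyl 2-(3-oxobutanoyl)malonate (formed as its sodium enolate) | COC(=O)C(C(=O)OC)C(=O)CC(C)=O | intermediate
5 | methyl 4-hydroxy-6-methyl-2-oxo-2H-pyran-3-carboxylate | COC(=O)C1=C(O)C=C(C)OC1=O | intermediate
6 | 3-methylbut-2-en-1-ol (prenol) | CC(C)=CCO | starting material
7 | methyl 6-methyl-4-(3-methylbut-2-enyloxy)-2-oxo-2H-pyran-3-carboxylate | COC(=O)C1=C(OCC=C(C)C)C=C(C)OC1=O | intermediate
8 | 2,4-dimethoxyphenol | COc1ccc(O)c(OC)c1 | starting material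
9 | 2-(hydroxymethyl)-4,6-dimethoxyphenol (formed as its magnesium phenoxide) | OCc1cc(OC)cc(OC)c1O | intermediate
10 | 2-hydroxy-3,5-dimethoxybenzaldehyde | O=Cc1cc(OC)cc(OC)c1O | intermediate
11 | trichloroethylene | ClC=C(Cl)Cl | starting material
12 | dichloroacetylene | ClC#CCl | intermediate
13 | 2-{[(E)-1,2-dichloroethenyl]oxy}-3,5-dimethoxybenzaldehyde | O=Cc1cc(OC)cc(OC)c1O/C(Cl)=C\Cl | intermediate
14 | (2-{[(E)-1,2-dichloroethenyl]oxy}-3,5-dimethoxyphenyl)methanol | OCc1cc(OC)cc(OC)c1O/C(Cl)=C\Cl | intermediate
15 | tert-butyl[(2-{[(E)-1,2-dichloroethenyl]oxy}-3,5-dimethoxyphenyl)methoxy]dimethylsilane | CC(C)(C)[Si](C)(C)OCc1cc(OC)cc(OC)c1O/C(Cl)=C\Cl | intermediate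
16 | tert-butyl({2-[(chloroethynyl)oxy]-3,5-dimethoxyphenyl}methoxy)dimethylsilane | ClC#COc1c(CO[Si](C)(C)C(C)(C)C)cc(OC)cc1OC | intermediate
17 | ({2-[(tert-butyldimethylsilyloxy)methyl]-4,6-dimethoxyphenoxy}ethynyl)lithium | [Li]C#COc1c(CO[Si](C)(C)C(C)(C)C)cc(OC)cc1OC | intermediate
18 | tert-butyl[(2-ethynyloxy-3,5-dimethoxyphenyl)methoxy]dimethylsilane | C#COc1c(CO[Si](C)(C)C(C)(C)C)cc(OC)cc1OC | intermediate
19 | methyl 8-{2-[(tert-butyldimethylsilyloxy)methyl]-4,6-dimethoxyphenoxy}-1-methyl-5-(3-methylbut-2-enyloxy)-3-oxo-2-oxabicyclo[2.2.2]octa-5,7-diene-4-carboxylate (racemic, transient) | COC(=O)C12C(=O)OC(C)(C=C1OCC=C(C)C)C=C2Oc1c(CO[Si](C)(C)C(C)(C)C)cc(OC)cc1OC | intermediate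
20 | methyl 2-{2-[(tert-butyldimethylsilyloxy)methyl]-4,6-dimethoxyphenoxy}-4-methyl-6-(3-methylbut-2-enyloxy)benzoate | COC(=O)c1c(OCC=C(C)C)cc(C)cc1Oc1c(CO[Si](C)(C)C(C)(C)C)cc(OC)cc1OC | intermediate
21 | methyl 2-[2-(hydroxymethyl)-4,6-dimethoxyphenoxy]-4-methyl-6-(3-methylbut-2-enyloxy)benzoate | COC(=O)c1c(OCC=C(C)C)cc(C)cc1Oc1c(CO)cc(OC)cc1OC | target

## Step count and risks

Total: 9 steps. Longest linear sequence: 7 steps (steps 3 to 9); the pyranone arm (steps 1 and 2) joins at step 8.

**Step 8 (key step, proposed new method).** The cycloaddition may be too slow at a temperature both partners tolerate. The 4-alkoxy group raises the LUMO of the pyranone, the 6-methyl group hinders the first bond, and an aryl ynol ether is a weaker donor than a ketene acetal. Oligomerisation of the alkyne, or on forcing loss or shift of the prenyl group, could then overtake ring formation. The fallback abandons ring construction and forms the ether bond by known chemistry; it sets out from prenol 6 and returns at target 21, so step 9 is not needed. Mitsunobu mono-etherification of commercial methyl 2,6-dihydroxy-4-methylbenzoate F1 with 6 (the second hydroxyl stays hydrogen-bonded to the ester) would give methyl 2-hydroxy-4-methyl-6-(3-methylbut-2-enyloxy)benzoate F2. Ligand-accelerated Ullmann coupling of F2 with commercial 2-bromo-3,5-dimethoxybenzaldehyde F3 (CuI, picolinic acid, K3PO4, DMSO, 90 °C; the ortho-formyl group activates the bromide) would give methyl 2-(2-formyl-4,6-dimethoxyphenoxy)-4-methyl-6-(3-methylbut-2-enyloxy)benzoate F4. NaBH4 reduction of the aldehyde then gives 21. The coupling joins a hindered pair, which is why it is the fallback and not the plan.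

**Step 7.** The terminal aryl ynol ether may decompose during isolation (hydration or oligomerisation on silica or on concentration), and ortho-lithiation between the methoxy groups may compete if the temperature rises. The fallback sets out from 15 and returns at 18: acetylide 17 is quenched with TMSCl instead of water to give the C-silylated ynol ether tert-butyl[(3,5-dimethoxy-2-{[(trimethylsilyl)ethynyl]oxy}phenyl)methoxy]dimethylsilane F5. This can be purified and stored, and is unmasked with K2CO3 in MeOH at 0 °C immediately before step 8.

**Step 2.** Alkylation may occur at the lactone carbonyl oxygen (giving the isomeric 2-alkoxy-4-pyranone) or with allylic transposition, and the strongly hydrogen-bonded enol may react sluggishly. The fallback reverses the polarity; it sets out from 5 and returns at 7. TsCl and Et3N would give methyl 6-methyl-4-[(4-methylbenzenesulfonyl)oxy]-2-oxo-2H-pyran-3-carboxylate F6, and addition–elimination of prenol 6 at C4 (Cs2CO3, MeCN, 0 °C) would fix the prenyl group on the 4-oxygen.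

**Step 1.** Acetylketene may dimerise or be consumed by O-acylation before the malonate enolate captures it at carbon. The fallback uses a discrete acyl donor; it sets out from 1 and returns at 5 through 4. Commercial 2-(2-methyl-1,3-dioxolan-2-yl)acetic acid F7 is activated with carbonyldiimidazole as 1-[2-(2-methyl-1,3-dioxolan-2-yl)acetyl]-1H-imidazole F8. Magnesium-mediated C-acylation of 1 (MgCl2, Et3N, MeCN) gives dimethyl 2-[2-(2-methyl-1,3-dioxolan-2-yl)acetyl]malonate F9. Aqueous HCl then removes the ketal to give 4, which lactonises to 5 on warming.

## Further compounds

F1 | step 8 | methyl 2,6-dihydroxy-4-methylbenzoate | COC(=O)c1c(O)cc(C)cc1O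
F2 | step 8 | methyl 2-hydroxy-4-methyl-6-(3-methylbut-2-enyloxy)benzoate | COC(=O)c1c(O)cc(C)cc1OCC=C(C)C
F3 | step 8 | 2-bromo-3,5-dimethoxybenzaldehyde | O=Cc1cc(OC)cc(OC)c1Br
F4 | step 8 | methyl 2-(2-formyl-4,6-dimethoxyphenoxy)-4-methyl-6-(3-methylbut-2-enyloxy)benzoate | COC(=O)c1c(OCC=C(C)C)cc(C)cc1Oc1c(C=O)cc(OC)cc1OC
F5 | step 7 | tert-butyl[(3,5-dimethoxy-2-{[(trimethylsilyl)ethynyl]oxy}phenyl)methoxy]dimethylsilane | C[Si](C)(C)C#COc1c(CO[Si](C)(C)C(C)(C)C)cc(OC)cc1OC
F6 | step 2 | methyl 6-methyl-4-[(4-methylbenzenesulfonyl)oxy]-2-oxo-2H-pyran-3-carboxylate | COC(=O)C1=C(OS(=O)(=O)c2ccc(C)cc2)C=C(C)OC1=O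
F7 | step 1 | 2-(2-methyl-1,3-dioxolan-2-yl)acetic acid | CC1(CC(=O)O)OCCO1
F8 | step 1 | 1-[2-(2-methyl-1,3-dioxolan-2-yl)acetyl]-1H-imidazole | CC1(CC(=O)n2ccnc2)OCCO1
F9 | step 1 | dimethyl 2-[2-(2-methyl-1,3-dioxolan-2-yl)acetyl]malonate | COC(=O)C(C(=O)OC)C(=O)CC1(C)OCCO1
A1 | alternative 1 | 6-methyl-4-(3-methylbut-2-enyloxy)-1-benzofuran-3(2H)-one | O=C1COc2cc(C)cc(OCC=C(C)C)c12
A2 | alternative 1 | (E)-6-(tert-butyldimethylsilyloxy)-1-methoxyhex-4-en-1-yn-3-one | COC#CC(=O)/C=C/CO[Si](C)(C)C(C)(C)C
A3 | alternative 1 | 6'-[(tert-butyldimethylsilyloxy)methyl]-2'-methoxy-6-methyl-4-(3-methylbut-2-enyloxy)-3H-spiro[1-benzofuran-2,1'-cyclohex-2-ene]-3,4'-dione (racemic mixture of diastereomers) | O=C1c2c(OCC=C(C)C)cc(C)cc2OC13C(OC)=CC(=O)CC3CO[Si](C)(C)C(C)(C)C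
A4 | alternative 2 | [(1-methoxy-3-methylbuta-1,3-dien-1-yl)oxy]trimethylsilane | COC(O[Si](C)(C)C)=CC(C)=C
A5 | alternative 2 | methyl 3-{2-[(tert-butyldimethylsilyloxy)methyl]-4,6-dimethoxyphenoxy}prop-2-ynoate | COC(=O)C#COc1c(CO[Si](C)(C)C(C)(C)C)cc(OC)cc1OC
A6 | alternative 2 | methyl 2-{2-[(tert-butyldimethylsilyloxy)methyl]-4,6-dimethoxyphenoxy}-6-hydroxy-4-methylbenzoate | COC(=O)c1c(O)cc(C)cc1Oc1c(CO[Si](C)(C)C(C)(C)C)cc(OC)cc1OC
A7 | alternative 3 | 3-(methoxymethoxy)-5-methyl-2-(trimethylsilyl)phenyl trifluoromethanesulfonate | COCOc1cc(C)cc(OS(=O)(=O)C(F)(F)F)c1[Si](C)(C)C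
A8 | alternative 3 | 2-[(tert-butyldimethylsilyloxy)methyl]-4,6-dimethoxyphenol | COc1cc(CO[Si](C)(C)C(C)(C)C)c(O)c(OC)c1
A9 | alternative 3 | 2-{2-[(tert-butyldimethylsilyloxy)methyl]-4,6-dimethoxyphenoxy}-6-(methoxymethoxy)-4-methylbenzoic acid | OC(=O)c1c(OCOC)cc(C)cc1Oc1c(CO[Si](C)(C)C(C)(C)C)cc(OC)cc1OC
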